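**Retrosynthetic overview**
- Numbering runs forward: farnesol 1 → epoxy alcohol 2 → (oxyphosphonium salt 3) → epoxy bromide 4 → (cations 5, 6, 7) → palisadin B 8.
- Key disconnection (one operation, 8 ⇒ 4): the C5a–C6 bond, the C9a–O bond and the C3=C4 double bond all come from open-chain epoxy bromide 4, in a bromonium-triggered cascade terminated by the epoxide oxygen.
- Ring order inside that step: bromocyclohexane first (Br+ on the terminal alkene, 6,7-alkene closes). The oxygen ring follows (epoxide O onto the cation, six-membered epoxonium) and expands to the oxepene by tertiary C–O cleavage and loss of H+.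
- 4 ⇒ 2 (C–Br by Appel reaction) ⇒ 1 (Sharpless epoxidation sets C-2; no Z-alkene or halohydrin has to be built).

Assumption: (2E,6E)-farnesol (≥95% E,E) and TBCO are bought; open-chain compounds are numbered as farnesanes (C-1 = CH2X) and the bicycle as a 1-benzoxepine (farnesane C-2, C-3, C-4, C-6, C-7, C-10 = benzoxepine C-2, C-3, C-4, C-5a, C-9a, C-7).

**Step 1**
Reactants: 1 (2E,6E)-farnesol
Product: 2 [(2S,3S)-3-[(3E)-4,8-dimethylnona-3,7-dien-1-yl]-3-methyloxiran-2-yl]methanol
Conditions: Ti(OiPr)4 (5 mol%), L-(+)-DET (7.5 mol%), t-BuOOH (2 equiv, anhydrous), 4 Å MS, CH2Cl2, −20 °C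
Reagents that add atoms: tert-butyl hydroperoxide, CC(C)(C)OO
Why: Katsuki–Sharpless asymmetric epoxidation: titanium binds the allylic hydroxyl so only the 2,3-alkene of the triene is epoxidised, and L-(+)-tartrate gives the (2S,3S)-epoxide (about 95% ee, as for geraniol), which fixes C-2 of the target (C-3 is destroyed later).

**Step 2**
Reactants: 2 [(2S,3S)-3-[(3E)-4,8-dimethylnona-3,7-dien-1-yl]-3-methyloxiran-2-yl]methanol
Product: 4 (2R,3S)-2-(bromomethyl)-3-[(3E)-4,8-dimethylnona-3,7-dien-1-yl]-3-methyloxirane, via alkoxyphosphonium bromide 3 (not isolated)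
Conditions: CBr4 (1.3 equiv), PPh3 (1.4 equiv), NaHCO3 (solid), CH2Cl2, −20 → 0 °C
Reagents that add atoms: carbon tetrabromide, BrC(Br)(Br)Br
Why: Appel reaction: the primary alcohol becomes oxyphosphonium salt 3 and is displaced by bromide (SN2 at C-1) under cold, buffered conditions that leave the trisubstituted epoxide intact; no stereocentre is touched (C-2 changes from S to R only through the CIP priority of CH2Br).

**Step 3**
Reactants: 4 (2R,3S)-2-(bromomethyl)-3-[(3E)-4,8-dimethylnona-3,7-dien-1-yl]-3-methyloxirane
Product: 8 palisadin B [(2R,5aS,7S,9aS)-7-bromo-2-(bromomethyl)-3,6,6,9a-tetramethyl-2,5,5a,6,7,8,9,9a-octahydro-1-benzoxepine], via bromocyclohexyl cation 5 (not isolated), via bicyclic epoxonium ion 6 (not isolated), via oxepanyl cation 7 (not isolated)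
Conditions: TBCO (1.0 equiv, in portions), MeNO2, 4 Å MS, −20 → 0 °C, dark; aq. Na2S2O3; SiO2 then AgNO3–SiO2 chromatography
Reagents that add atoms: 2,4,4,6-tetrabromocyclohexa-2,5-dien-1-one (TBCO), O=C1C(Br)=CC(Br)(Br)C=C1Br
Why: Proposed new method: TBCO transfers Br+ to the most accessible, terminal 10,11-alkene and the (E)-6,7-alkene opens the bromonium ion through a chair (anti addition, equatorial Br, giving cation 5), the epoxide oxygen then captures the tertiary C-7 cation through a six-membered transition state (epoxonium 6, O equatorial, trans ring fusion), the tertiary C-3–O bond of 6 ionises so that the oxygen stays on C-2 and the ring grows to the seven-membered cation 7, and tribromophenoxide removes a proton from C-4 to give the ring (cis) C3=C4 alkene of 8; C-2 is the untouched Sharpless centre, the relative configuration of C-5a, C-7 and C-9a follows from the chair and the E-alkene, but the remote epoxide does not control which face of the terminal alkene is brominated, so 8 forms together with its (2R,5aR,7R,9aR)-diastereomer (about 1:1 at best) and is separated by chromatography with the ee of 2; closest known reaction types are TBCO bromonium-initiated polyene cyclisations with oxygen termination (nerolidol to 3-bromocaparrapi oxide) and endo-selective epoxonium-opening cascades of polyepoxides that give oxepanes.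

**Compound list**
1 | (2E,6E)-farnesol, (2E,6E)-3,7,11-trimethyldodeca-2,6,10-trien-1-ol | OC/C=C(\C)CC/C=C(\C)CCC=C(C)C | starting material
2 | (2S,3S)-2,3-epoxyfarnesol, [(2S,3S)-3-[(3E)-4,8-dimethylnona-3,7-dien-1-yl]-3-methyloxiran-2-yl]methanol | OC[C@@H]1O[C@@]1(C)CC/C=C(\C)CCC=C(C)C | intermediate
3 | alkoxyphosphonium bromide, {[(2S,3S)-3-[(3E)-4,8-dimethylnona-3,7-dien-1-yl]-3-methyloxiran-2-yl]methoxy}triphenylphosphonium bromide | [Br-].C(O[P+](c1ccccc1)(c1ccccc1)c1ccccc1)[C@@H]1O[C@@]1(C)CC/C=C(\C)CCC=C(C)C | intermediate (not isolated)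
4 | (2R,3S)-2-(bromomethyl)-3-[(3E)-4,8-dimethylnona-3,7-dien-1-yl]-3-methyloxirane | BrC[C@@H]1O[C@@]1(C)CC/C=C(\C)CCC=C(C)C | intermediate
5 | bromocyclohexyl cation (4-bromo-1,3,3-trimethylcyclohexyl cation carrying the 2-(epoxy-bromobutyl) side chain at C-2) | BrC[C@@H]1O[C@@]1(C)CC[C@@H]2[C+](C)CC[C@H](Br)C2(C)C | intermediate (not isolated)
6 | bicyclic epoxonium ion (oxiranium O bonded to C-2, C-3 and C-7, fused to the trans-bromodecalin-type oxa-ring) | BrC[C@@H]1[O+]2[C@@]1(C)CC[C@@H]3[C@]2(C)CC[C@H](Br)C3(C)C | intermediate (not isolated)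
7 | oxepanyl cation (ring-expanded tertiary C-3 cation of the 1-benzoxepane) | C[C+]1CC[C@H]2C(C)(C)[C@@H](Br)CC[C@]2(C)O[C@H]1CBr | intermediate (not isolated)
8 | palisadin B, (2R,5aS,7S,9aS)-7-bromo-2-(bromomethyl)-3,6,6,9a-tetramethyl-2,5,5a,6,7,8,9,9a-octahydro-1-benzoxepine | CC1=CC[C@H]2C(C)(C)[C@@H](Br)CC[C@]2(C)O[C@H]1CBr | target

**Totals**
Total step count: 3. Longest linear sequence: 3.

**Steps most likely to fail, with fallbacks**

Step 3 is by far the riskiest. The cascade is unproven, and the face of the terminal alkene is not controlled. Compound 8 is probably the minor partner of its (2R,5aR,7R,9aR)-diastereomer, because its epoxonium 6 carries the C-3 methyl syn to the angular methyl. Side paths are bromination of the 6,7-alkene, loss of H+ from 5 to monocyclic trienes, exocyclic-methylene or 1,2-hydride-shift products from 7, and over-bromination of the ring alkene. A realistic expectation is 10–20% of 8. The fallback sets out from 4 and returns at 8; it replaces the bromonium trigger by mercury(II) and brings in bromine afterwards. Compound 4 is treated with Hg(OTf)2·PhNMe2 in MeNO2 at −20 °C; mercurinium formation is reversible and more selective for the terminal alkene, and the same epoxonium, ring-expansion and elimination sequence follows. Aqueous KBr work-up gives the organomercury bromide bromo[(2R,5aS,7S,9aS)-2-(bromomethyl)-3,6,6,9a-tetramethyl-2,5,5a,6,7,8,9,9a-octahydro-1-benzoxepin-7-yl]mercury F1, whose diastereomers are separated by crystallisation. One equivalent of Br2·pyridine with LiBr under O2 at −40 °C (SE2, retention) then turns C–Hg into the equatorial C–Br bond of 8; the single equivalent and low temperature are meant to spare the ring alkene, which is the weak point of this fallback.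

Step 2 is the next risk. Bromide or traces of HBr may open the epoxide during the Appel reaction, and the CH2Br group lowers the nucleophilicity of the epoxide oxygen needed in step 3. The fallback sets out from 2 and returns at 8; it postpones the bromination. The TBCO cascade is run on 2 itself to give the hydroxymethyl oxepene [(2R,5aS,7S,9aS)-7-bromo-3,6,6,9a-tetramethyl-2,5,5a,6,7,8,9,9a-octahydro-1-benzoxepin-2-yl]methanol F2. Appel bromination (CBr4, PPh3, CH2Cl2, 0 °C) of this primary alcohol, which no longer holds an epoxide, gives 8.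

Step 1 is reliable, but about 95% ee leaves a few percent of the enantiomeric series, and the diastereomer separation of step 3 does not remove it. The fallback sets out from 2 and returns at 2; it upgrades the ee through a crystalline derivative. Compound 2 is acylated with 3,5-dinitrobenzoyl chloride (Et3N, DMAP) to the ester [(2S,3S)-3-[(3E)-4,8-dimethylnona-3,7-dien-1-yl]-3-methyloxiran-2-yl]methyl 3,5-dinitrobenzoate F3. This is recrystallised to >99% ee and cleaved with K2CO3 in MeOH to give 2 again.

**Further compounds**
F1 | step 3 | bromo[(2R,5aS,7S,9aS)-2-(bromomethyl)-3,6,6,9a-tetramethyl-2,5,5a,6,7,8,9,9a-octahydro-1-benzoxepin-7-yl]mercury | CC1=CC[C@H]2C(C)(C)[C@@H]([Hg]Br)CC[C@]2(C)O[C@H]1CBr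
F2 | step 2 | [(2R,5aS,7S,9aS)-7-bromo-3,6,6,9a-tetramethyl-2,5,5a,6,7,8,9,9a-octahydro-1-benzoxepin-2-yl]methanol | CC1=CC[C@H]2C(C)(C)[C@@H](Br)CC[C@]2(C)O[C@H]1CO
F3 | step 1 | [(2S,3S)-3-[(3E)-4,8-dimethylnona-3,7-dien-1-yl]-3-methyloxiran-2-yl]methyl 3,5-dinitrobenzoate | O=C(OC[C@@H]1O[C@@]1(C)CC/C=C(\C)CCC=C(C)C)c1cc(cc(c1)[N+](=O)[O-])[N+](=O)[O-]
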